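**Retrosynthetic overview** (benzofuran numbering; ring A = benzo ring C3a–C7a, ring B = dihydrofuran ring O1–C2–C3–C3a–C7a, ring C = aryl group on C2)

1. The target is traced back to its ring C silyl ether, and the (E)-propenyl group at C5 to a Suzuki–Miyaura coupling of a C5 chloride.
2. Key disconnection C3a–C3: ring B is the only ring made, closed by 5-exo-trig cyclization of a C3a aryl radical onto the vinyl group of an aryl 1-arylallyl ether; rings A and C are bought as arenes.
3. Enabling feature: O1 sits on C7a, ortho to C3a, and is bonded to the stereogenic C2 that carries ring C and the future C3. A radical at C3a is therefore five atoms from the alkene terminus and C2 relays its configuration to C3; C3 itself cannot carry a metal or a negative charge, because O1 on C2 would leave by β-elimination.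
4. The ether comes from an iridium-catalysed asymmetric allylic etherification of 4-chloro-2-iodo-6-methoxyphenol with a silyl-protected sinapyl methyl carbonate, which sets C2.
5. The iodophenol comes from 4-chloro-2-methoxyphenol; the carbonate comes from syringaldehyde by silylation, Wittig olefination, reduction and acylation.

Key step: step 7

Assumption: the ligand antipode written in step 6, (Ra,Rc,Rc), is taken to be the one that delivers the (R)-ether from an (E)-cinnamyl-type carbonate and an aryloxide; if the facial sense is the opposite, the mirror-image ligand is used and nothing else changes.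

**Route**

Step 1
Reactants: 1 4-chloro-2-methoxyphenol
Product: 2 4-chloro-2-iodo-6-methoxyphenol
Conditions: I2, KI, NaOH (1 equiv), H2O–MeOH, 0 °C to rt
Reagents that add atoms: iodine, [I][I]
Why: Electrophilic aromatic iodination of the phenoxide should occur at the only free position ortho to the oxygen (para is blocked by chlorine), which is far more activated than the positions served only by the methoxy group.

Step 2
Reactants: 3 syringaldehyde (4-hydroxy-3,5-dimethoxybenzaldehyde)
Product: 4 3,5-dimethoxy-4-(triisopropylsilyloxy)benzaldehyde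
Conditions: i-Pr3SiCl, imidazole, DMF, rt
Reagents that add atoms: chlorotriisopropylsilane, CC(C)[Si](Cl)(C(C)C)C(C)C
Why: Imidazole-promoted silyl ether formation masks the ring C phenol as a base-, hydride- and radical-stable triisopropylsilyl ether that fluoride removes in the last step.

Step 3
Reactants: 4 3,5-dimethoxy-4-(triisopropylsilyloxy)benzaldehyde
Product: 5 ethyl (E)-3-[3,5-dimethoxy-4-(triisopropylsilyloxy)phenyl]prop-2-enoate
Conditions: Ph3P=CHCO2Et, toluene, 80 °C
Reagents that add atoms: ethyl (triphenylphosphoranylidene)acetate, CCOC(=O)C=P(c1ccccc1)(c1ccccc1)c1ccccc1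
Why: Wittig olefination with a stabilised ylide should give the (E)-cinnamate.

Step 4
Reactants: 5 ethyl (E)-3-[3,5-dimethoxy-4-(triisopropylsilyloxy)phenyl]prop-2-enoate
Product: 6 (E)-3-[3,5-dimethoxy-4-(triisopropylsilyloxy)phenyl]prop-2-en-1-ol
Conditions: i-Bu2AlH (2.2 equiv), CH2Cl2, −78 to 0 °C; aq. potassium sodium tartrate (KNaC4H4O6)
Reagents that add atoms: none
Why: 1,2-Reduction of the conjugated ester by an aluminium hydride at low temperature should give the allylic alcohol without touching the alkene or the silyl ether.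

Step 5
Reactants: 6 (E)-3-[3,5-dimethoxy-4-(triisopropylsilyloxy)phenyl]prop-2-en-1-ol
Product: 7 (E)-3-[3,5-dimethoxy-4-(triisopropylsilyloxy)phenyl]prop-2-en-1-yl methyl carbonate
Conditions: ClCO2Me, pyridine, CH2Cl2, 0 °C
Reagents that add atoms: methyl chloroformate, COC(=O)Cl
Why: Acylation of the primary allylic alcohol with a chloroformate gives the linear methyl carbonate that serves as the leaving group for iridium.

Step 6
Reactants: 2 4-chloro-2-iodo-6-methoxyphenol; 7 (E)-3-[3,5-dimethoxy-4-(triisopropylsilyloxy)phenyl]prop-2-en-1-yl methyl carbonate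
Product: 9 5-chloro-1-iodo-3-methoxy-2-{(1R)-1-[3,5-dimethoxy-4-(triisopropylsilyloxy)phenyl]prop-2-en-1-yloxy}benzene, via lithium aryloxide 8 (not isolated)
Conditions: LiN(SiMe3)2 (1 equiv), THF, 0 °C; then 7, [Ir(cod)Cl]2 (2 mol%), phosphoramidite (Ra,Rc,Rc)-PA [binaphthol-derived N,N-bis(1-phenylethyl)phosphoramidite] (4 mol%, catalyst pre-formed with n-PrNH2), THF, rt to 50 °C
Reagents that add atoms: none
Why: Iridium-catalysed asymmetric allylic etherification, in which the aryloxide attacks the cyclometalated (π-allyl)iridium phosphoramidite intermediate at its aryl-substituted terminus on the face away from the metal, should give the branched ether and sets C2 by catalyst control.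

Step 7
Reactants: 9 5-chloro-1-iodo-3-methoxy-2-{(1R)-1-[3,5-dimethoxy-4-(triisopropylsilyloxy)phenyl]prop-2-en-1-yloxy}benzene
Product: 12 (2R,3R)-5-chloro-7-methoxy-3-methyl-2-[3,5-dimethoxy-4-(triisopropylsilyloxy)phenyl]-2,3-dihydro-1-benzofuran, via aryl radical 10 (not isolated), via primary alkyl radical 11 (not isolated)
Conditions: (Me3Si)3SiH (1.3 equiv), Et3B (0.3 equiv, in portions), trace air, toluene (0.02 M), −40 °C
Reagents that add atoms: none
Why: Et3B and traces of O2 start a silyl radical chain in which (Me3Si)3Si• abstracts iodine from C3a of 9, the σ-aryl radical 10 adds to the internal carbon of the vinyl group to form the C3a–C3 bond, and the primary radical 11 takes a hydrogen atom from the silane, which turns the alkene terminus into the C3 methyl group and carries the chain. The closest known reaction type is the silane- or stannane-mediated aryl radical cyclization of 2-haloaryl allyl ethers to 3-methyl-2,3-dihydrobenzofurans. Ring B, the only ring closed, forms in the 5-exo-trig mode, which is favoured stereoelectronically over 6-endo attack at the alkene terminus. The new stereocentre C3 is set by the existing C2 centre: in the chair-like transition state ring C sits pseudo-equatorial, so the aryl radical adds to the alkene face anti to ring C and the 2,3-trans (2R,3R) isomer should predominate, the low temperature sharpening this preference. The step needs C–I over C–Cl selectivity, secured by the much weaker C–I bond, and needs ring closure to outrun 1,5-hydrogen transfer from C2–H, attack on ring C and direct reduction, secured by the short oxygen tether, the fast 5-exo closure and high dilution, while the excess of silane at low temperature traps 11 before a neophyl-type ring expansion to the chroman. The arene side is activated because a carbanion or metal at C3 would expel O1 by β-elimination, whereas radical 11 has no such exit.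

Step 8
Reactants: 12 (2R,3R)-5-chloro-7-methoxy-3-methyl-2-[3,5-dimethoxy-4-(triisopropylsilyloxy)phenyl]-2,3-dihydro-1-benzofuran
Product: 13 (2R,3R)-7-methoxy-3-methyl-5-[(E)-prop-1-en-1-yl]-2-[3,5-dimethoxy-4-(triisopropylsilyloxy)phenyl]-2,3-dihydro-1-benzofuran
Conditions: (E)-propenylboronic acid pinacol ester, Pd(OAc)2 (3 mol%), SPhos (6 mol%), K3PO4, toluene–H2O (10:1), 90 °C
Reagents that add atoms: (E)-4,4,5,5-tetramethyl-2-(prop-1-en-1-yl)-1,3,2-dioxaborolane, C/C=C/B1OC(C)(C)C(C)(C)O1
Why: Suzuki–Miyaura coupling with a dialkylbiarylphosphine ligand should activate the electron-rich aryl chloride and transfer the propenyl group with retention of its (E) geometry, and it is placed after ring closure because zerovalent palladium would ionise the allylic aryl ether 9 but not the saturated ring B ether.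

Step 9
Reactants: 13 (2R,3R)-7-methoxy-3-methyl-5-[(E)-prop-1-en-1-yl]-2-[3,5-dimethoxy-4-(triisopropylsilyloxy)phenyl]-2,3-dihydro-1-benzofuran
Product: 14 4-{(2R,3R)-7-methoxy-3-methyl-5-[(E)-prop-1-en-1-yl]-2,3-dihydro-1-benzofuran-2-yl}-2,6-dimethoxyphenol
Conditions: Bu4NF (1.2 equiv), AcOH (1.5 equiv), THF, 0 °C
Reagents that add atoms: none
Why: Fluoride-mediated desilylation buffered with acetic acid should free the ring C phenol while keeping it protonated, so that the O1–C2 bond is not opened through the para-quinone methide and C2 is not scrambled.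

**Compound list**

1 | 4-chloro-2-methoxyphenol | COc1cc(Cl)ccc1O | starting material
2 | 4-chloro-2-iodo-6-methoxyphenol | COc1cc(Cl)cc(I)c1O | intermediate
3 | syringaldehyde (4-hydroxy-3,5-dimethoxybenzaldehyde) | COc1cc(C=O)cc(OC)c1O | starting material
4 | 3,5-dimethoxy-4-(triisopropylsilyloxy)benzaldehyde | COc1cc(C=O)cc(OC)c1O[Si](C(C)C)(C(C)C)C(C)C | intermediate
5 | ethyl (E)-3-[3,5-dimethoxy-4-(triisopropylsilyloxy)phenyl]prop-2-enoate | CCOC(=O)/C=C/c1cc(OC)c(O[Si](C(C)C)(C(C)C)C(C)C)c(OC)c1 | intermediate
6 | (E)-3-[3,5-dimethoxy-4-(triisopropylsilyloxy)phenyl]prop-2-en-1-ol | OC/C=C/c1cc(OC)c(O[Si](C(C)C)(C(C)C)C(C)C)c(OC)c1 | intermediate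
7 | (E)-3-[3,5-dimethoxy-4-(triisopropylsilyloxy)phenyl]prop-2-en-1-yl methyl carbonate | COC(=O)OC/C=C/c1cc(OC)c(O[Si](C(C)C)(C(C)C)C(C)C)c(OC)c1 | intermediate
8 | lithium 4-chloro-2-iodo-6-methoxyphenolate (formed in the flask) | [Li+].COc1cc(Cl)cc(I)c1[O-] | intermediate
9 | 5-chloro-1-iodo-3-methoxy-2-{(1R)-1-[3,5-dimethoxy-4-(triisopropylsilyloxy)phenyl]prop-2-en-1-yloxy}benzene | C=C[C@H](c1cc(OC)c(O[Si](C(C)C)(C(C)C)C(C)C)c(OC)c1)Oc1c(I)cc(Cl)cc1OC | intermediate
10 | aryl radical from 9: unpaired electron on the ring carbon that carried iodine, (R) centre unchanged (formed in the flask) | C=C[C@H](c1cc(OC)c(O[Si](C(C)C)(C(C)C)C(C)C)c(OC)c1)Oc1[c]cc(Cl)cc1OC | intermediate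
11 | {(2R,3R)-5-chloro-7-methoxy-2-[3,5-dimethoxy-4-(triisopropylsilyloxy)phenyl]-2,3-dihydro-1-benzofuran-3-yl}methyl radical (formed in the flask) | Clc1cc(OC)c2c(c1)[C@@H]([CH2])[C@H](c1cc(OC)c(O[Si](C(C)C)(C(C)C)C(C)C)c(OC)c1)O2 | intermediate
12 | (2R,3R)-5-chloro-7-methoxy-3-methyl-2-[3,5-dimethoxy-4-(triisopropylsilyloxy)phenyl]-2,3-dihydro-1-benzofuran (2,3-trans) | Clc1cc(OC)c2c(c1)[C@@H](C)[C@H](c1cc(OC)c(O[Si](C(C)C)(C(C)C)C(C)C)c(OC)c1)O2 | intermediate
13 | (2R,3R)-7-methoxy-3-methyl-5-[(E)-prop-1-en-1-yl]-2-[3,5-dimethoxy-4-(triisopropylsilyloxy)phenyl]-2,3-dihydro-1-benzofuran | C/C=C/c1cc(OC)c2c(c1)[C@@H](C)[C@H](c1cc(OC)c(O[Si](C(C)C)(C(C)C)C(C)C)c(OC)c1)O2 | intermediate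
14 | 4-{(2R,3R)-7-methoxy-3-methyl-5-[(E)-prop-1-en-1-yl]-2,3-dihydro-1-benzofuran-2-yl}-2,6-dimethoxyphenol | C/C=C/c1cc(OC)c2c(c1)[C@@H](C)[C@H](c1cc(OC)c(O)c(OC)c1)O2 | target

**Step count and risks**

Total step count: 9. Longest linear sequence: 8 steps (3 to 14, steps 2 to 9).

Steps most likely to fail:

Step 7 (key step). The two faces of the unsubstituted vinyl group may be discriminated too weakly, giving a trans/cis mixture at C3. The cis isomer is of no use, because later equilibration at C2 would turn it into the enantiomer of the target. 1,5-Hydrogen transfer from C2–H is a second leak. The fallback changes the stereocontrol element by adding a temporary substituent. It sets out from 2 and 4 by way of the propargyl ether F3 described under step 6 and comes back at 12. Bromination of the terminal alkyne of F3 (N-bromosuccinimide, AgNO3 cat., acetone) would give the bromoalkyne F4. Hydroboration with Cy2BH followed by protonolysis with AcOH would give the (Z)-bromoalkene F5. In F5 the bromine is cis to C2, so allylic 1,3-strain holds C2–H in the alkene plane and leaves ring C and O1 on opposite faces; the oxygen-tethered aryl radical can then only add anti to ring C. Treatment with (Me3Si)3SiH (2.5 equiv), Et3B and trace air in toluene at −40 °C to rt would cyclize F5 to the 3-(bromomethyl) compound F6, formed in the flask, and the same silane would then reduce its C–Br bond to give 12.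

Step 6. Allylic substitution may be slow or unselective with the hindered, weakly nucleophilic 2,6-disubstituted aryloxide, and reversible ionisation of the electron-rich allylic ether may erode the enantiomeric purity and the branched-to-linear selectivity. The fallback sets out from aldehyde 4 and iodophenol 2 and comes back at ether 9. Addition of HC≡CMgBr to 4 (THF, 0 °C) would give the racemic propargylic alcohol F1, and acetylation (Ac2O, pyridine) its acetate F2. Copper-catalysed enantioselective propargylic etherification of F2 with 2 (CuOTf·½C6H6, chiral pybox ligand, i-Pr2NEt, THF, 0 °C) runs through a copper allenylidene and is therefore enantioconvergent; it would give the (R)-propargyl ether F3. Semihydrogenation of the terminal alkyne (H2, Pd/CaCO3 poisoned with Pb(OAc)2, quinoline, EtOAc) would return 9.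

Step 8. Oxidative addition into the electron-rich C5–Cl bond may be sluggish, so that protodeboronation of the alkenylboronate or base-induced loss of the silyl group takes over. The fallback reverses the roles of the coupling partners. It sets out from 12 and comes back at 13. Miyaura borylation of 12 (B2pin2, Pd2(dba)3, XPhos, KOAc, dioxane, 100 °C) would give the aryl boronate F7. Suzuki–Miyaura coupling of F7 with (E)-1-bromoprop-1-ene (Pd(PPh3)4, aq. K2CO3, THF, 60 °C) proceeds with retention of alkene geometry and would give 13.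

**Further compounds**

F1 | step 6 | racemic 1-[3,5-dimethoxy-4-(triisopropylsilyloxy)phenyl]prop-2-yn-1-ol | C#CC(O)c1cc(OC)c(O[Si](C(C)C)(C(C)C)C(C)C)c(OC)c1
F2 | step 6 | racemic 1-[3,5-dimethoxy-4-(triisopropylsilyloxy)phenyl]prop-2-yn-1-yl acetate | C#CC(OC(C)=O)c1cc(OC)c(O[Si](C(C)C)(C(C)C)C(C)C)c(OC)c1
F3 | step 6 | 5-chloro-1-iodo-3-methoxy-2-{(1R)-1-[3,5-dimethoxy-4-(triisopropylsilyloxy)phenyl]prop-2-yn-1-yloxy}benzene | C#C[C@H](c1cc(OC)c(O[Si](C(C)C)(C(C)C)C(C)C)c(OC)c1)Oc1c(I)cc(Cl)cc1OC
F4 | step 7 | 2-{(1S)-3-bromo-1-[3,5-dimethoxy-4-(triisopropylsilyloxy)phenyl]prop-2-yn-1-yloxy}-5-chloro-1-iodo-3-methoxybenzene (same spatial arrangement as F3; the descriptor changes because bromoethynyl outranks aryl) | BrC#C[C@H](c1cc(OC)c(O[Si](C(C)C)(C(C)C)C(C)C)c(OC)c1)Oc1c(I)cc(Cl)cc1OC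
F5 | step 7 | 2-{(1R,2Z)-3-bromo-1-[3,5-dimethoxy-4-(triisopropylsilyloxy)phenyl]prop-2-en-1-yloxy}-5-chloro-1-iodo-3-methoxybenzene | Br/C=C\[C@H](c1cc(OC)c(O[Si](C(C)C)(C(C)C)C(C)C)c(OC)c1)Oc1c(I)cc(Cl)cc1OC
F6 | step 7 | (2R,3R)-3-(bromomethyl)-5-chloro-7-methoxy-2-[3,5-dimethoxy-4-(triisopropylsilyloxy)phenyl]-2,3-dihydro-1-benzofuran (formed in the flask) | Clc1cc(OC)c2c(c1)[C@@H](CBr)[C@H](c1cc(OC)c(O[Si](C(C)C)(C(C)C)C(C)C)c(OC)c1)O2
F7 | step 8 | (2R,3R)-7-methoxy-3-methyl-5-(4,4,5,5-tetramethyl-1,3,2-dioxaborolan-2-yl)-2-[3,5-dimethoxy-4-(triisopropylsilyloxy)phenyl]-2,3-dihydro-1-benzofuran | CC1(C)OB(OC1(C)C)c1cc(OC)c2c(c1)[C@@H](C)[C@H](c1cc(OC)c(O[Si](C(C)C)(C(C)C)C(C)C)c(OC)c1)O2
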